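**Plan**
- Retrosynthesis: the chain is cut at C11'=C12' (Wittig: C25 ylide carrying ring A + C15 hydroxy aldehyde carrying ring B) and at C11=C12 (Wittig: C15 ylide of ring A + C10 dialdehyde). Both C15 pieces go back through C9=C10 and C7=C8 olefinations to one ring aldehyde, whose ring is cut at C1–C6.
- Enabling feature: in ring A (C1–C6) the only stereocentre, C6, lies between the gem-dimethyl carbon C1 and the C4=C5 double bond. This is the pattern left when a C5=C6 alkene closes onto a C1 cation and a group leaves from C4. Ring B (C1'–C6') has the same C6' centre in the same spatial sense, so one cyclisation product feeds both rings.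
- Forward order: acyclic allylsilane (steps 1–9), ring closure (step 10), (S)-α-ionone 17 (steps 11–13). Branch a gives the C15 salt, the C25 aldehyde and the C25 salt (steps 14–18). Branch b oxygenates C3' and builds the C15 hydroxy aldehyde (steps 19–24). Step 25 joins them.
- Stereochemistry: a CBS reduction sets an allylic carbinol, which is relayed to the C–Si centre by syn SN2' silylation and to C6/C6' by anti SE2' ring closure. C3' comes from ring-controlled hydride addition cis to the C6' side chain. Chain alkenes are E from olefination and thermal equilibration.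

Key step: step 10

Assumption: the SMILES is read as all-E (3S,6S,6'S)-ε,ε-caroten-3-ol with the hydroxyl trans to the C6' side chain; carotenoid numbering is used for ring positions, and Z isomers from steps 13, 15, 16, 23 and 25 are taken to be removed by crystallisation or chromatography or equilibrated on warming.

**Route**

Step 1
Reactants: 1 5,5-dimethyldihydrofuran-2(3H)-one
Product: 2 5,5-dimethyltetrahydrofuran-2-ol
Conditions: i-Bu2AlH (1.1 equiv), CH2Cl2, −78 °C
Reagents that add atoms: none
Why: partial lactone reduction, since one equivalent of i-Bu2AlH at low temperature stops at the aluminium hemiacetal, which gives the lactol on work-up.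

Step 2
Reactants: 2 5,5-dimethyltetrahydrofuran-2-ol; 3 ethyl 2-(triphenylphosphoranylidene)propanoate
Product: 4 ethyl (E)-6-hydroxy-2,6-dimethylhept-2-enoate
Conditions: toluene, 80 °C
Reagents that add atoms: none
Why: Wittig olefination, in which the lactol supplies the open hydroxy aldehyde and the stabilised ylide should give the E trisubstituted enoate with the ester trans to the chain.

Step 3
Reactants: 4 ethyl (E)-6-hydroxy-2,6-dimethylhept-2-enoate
Product: 5 ethyl (E)-2,6-dimethyl-6-[(trimethylsilyl)oxy]hept-2-enoate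
Conditions: 1-(trimethylsilyl)imidazole, CH2Cl2, 23 °C
Reagents that add atoms: 1-(trimethylsilyl)imidazole C[Si](C)(C)n1ccnc1
Why: O-silylation, as the N-silylimidazole silylates even a tertiary alcohol under neutral conditions and the ether keeps a free alkoxide out of the organometallic steps 4, 5 and 9.

Step 4
Reactants: 5 ethyl (E)-2,6-dimethyl-6-[(trimethylsilyl)oxy]hept-2-enoate
Product: 6 (E)-N-methoxy-N,2,6-trimethyl-6-[(trimethylsilyl)oxy]hept-2-enamide
Conditions: MeNH(OMe)·HCl, i-PrMgCl, THF, −20 → 0 °C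
Reagents that add atoms: N,O-dimethylhydroxylamine hydrochloride CNOC.Cl
Why: Weinreb amide formation by aminolysis of the ester with the chloromagnesium amide, which attacks the α-branched conjugated ester at the carbonyl carbon.

Step 5
Reactants: 6 (E)-N-methoxy-N,2,6-trimethyl-6-[(trimethylsilyl)oxy]hept-2-enamide
Product: 7 (E)-1-chloro-3,7-dimethyl-7-[(trimethylsilyl)oxy]oct-3-en-2-one
Conditions: ICH2Cl, MeLi·LiBr, THF–Et2O, −78 °C
Reagents that add atoms: chloroiodomethane ClCI
Why: carbenoid homologation of a Weinreb amide, in which chloromethyllithium made by iodine–lithium exchange adds once at the carbonyl because the chelated tetrahedral adduct survives until the quench.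

Step 6
Reactants: 7 (E)-1-chloro-3,7-dimethyl-7-[(trimethylsilyl)oxy]oct-3-en-2-one
Product: 8 (E)-3,7-dimethyl-2-oxo-7-[(trimethylsilyl)oxy]oct-3-en-1-yl pivalate
Conditions: t-BuCO2H, K2CO3, NaI (10 mol %), DMF, 23 °C
Reagents that add atoms: pivalic acid CC(C)(C)C(=O)O
Why: SN2 displacement of an activated α-chloro ketone by a carboxylate, assisted by iodide, which installs the pivalate that the ring closure later carries as a spectator.

Step 7
Reactants: 8 (E)-3,7-dimethyl-2-oxo-7-[(trimethylsilyl)oxy]oct-3-en-1-yl pivalate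
Product: 9 (2S,3E)-2-hydroxy-3,7-dimethyl-7-[(trimethylsilyl)oxy]oct-3-en-1-yl pivalate
Conditions: (S)-1-methyl-3,3-diphenyltetrahydro-1H,3H-pyrrolo[1,2-c][1,3,2]oxazaborole (20 mol %), catecholborane, toluene, −78 °C
Reagents that add atoms: none
Why: CBS reduction, in which the α-methylalkenyl group acts as the large and CH2OPiv as the small ketone substituent, so the (S)-catalyst should deliver hydride 1,2 to the face that gives the (S)-carbinol.

Step 8
Reactants: 9 (2S,3E)-2-hydroxy-3,7-dimethyl-7-[(trimethylsilyl)oxy]oct-3-en-1-yl pivalate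
Product: 10 (2S,3E)-3,7-dimethyl-2-[(phenylcarbamoyl)oxy]-7-[(trimethylsilyl)oxy]oct-3-en-1-yl pivalate
Conditions: PhNCO, Et3N (10 mol %), CH2Cl2, 23 °C
Reagents that add atoms: phenyl isocyanate O=C=Nc1ccccc1
Why: carbamoylation of a secondary alcohol by an aryl isocyanate, which needs no strong base, so the neighbouring pivalate should not migrate and the carbinol centre is untouched.

Step 9
Reactants: 10 (2S,3E)-3,7-dimethyl-2-[(phenylcarbamoyl)oxy]-7-[(trimethylsilyl)oxy]oct-3-en-1-yl pivalate; 11 chlorodimethylphenylsilane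
Product: 13 (2E,4S)-4-[dimethyl(phenyl)silyl]-7-hydroxy-3,7-dimethyloct-2-en-1-yl pivalate, via trimethylsilyl ether 12 (not isolated)
Conditions: n-BuLi (1.0 equiv), THF, −78 °C; CuI, PPh3, −78 → 0 °C; PhMe2SiLi (1.0 equiv, from 11 and Li, THF, 0 °C), −78 → 0 °C; then citric acid, MeOH, 23 °C
Reagents that add atoms: none
Why: syn SN2' silylation of an allylic N-phenylcarbamate by an amidocuprate, in which the single equivalent of silicon is delivered from the carbamate nitrogen to the distal alkene carbon on the face of the leaving oxygen, so the (S)-carbinol becomes the (S)-silane, the E alkene arises from the conformer with the carbinol hydrogen eclipsing the old double bond (a minor Z isomer formed through the other conformer would carry the opposite silicon configuration and lead to the same ring enantiomer), and mild acidic methanolysis then frees the tertiary alcohol.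

Step 10
Reactants: 13 (2E,4S)-4-[dimethyl(phenyl)silyl]-7-hydroxy-3,7-dimethyloct-2-en-1-yl pivalate
Product: 14 [(1S)-2,6,6-trimethylcyclohex-2-en-1-yl]methyl pivalate
Conditions: SnCl4 (1.1 equiv), 2,6-di-tert-butyl-4-methylpyridine (0.3 equiv), CH2Cl2, −78 °C
Reagents that add atoms: none
Why: SnCl4 ionises the tertiary alcohol (carotenoid C1), the C5=C6 double bond attacks the cation through C6 so that the C1–C6 bond forms, the charge building up at C5 is stabilised by the C4–Si bond lying parallel to the π system, and loss of silicon leaves the C4=C5 double bond and no other alkene isomer. The closest known reaction types are the Lewis-acid allylation of tertiary alcohols by allylsilanes and the allylsilane-terminated cation–olefin cyclisation of terpenoid chains (SE2'). The six-membered ring closes in a chair-like 6-endo-trig mode in which both carbons of the attacked alkene become ring atoms. The new C6 stereocentre is controlled by the silicon-bearing C4 centre: the tether and silicon must lie on opposite faces of the E double bond, attack at C6 is anti to silicon, and (S)-C4 therefore gives (S)-C6. The step needs ring closure to be faster than proton loss from the C1 cation, protonolysis of the C–Si bond and silicon-assisted loss of the pivalate; the high nucleophilicity of an allylsilane that reacts through a tertiary β-silyl cation, the hindered pyridine buffer, the low temperature and the poor leaving-group ability of a primary pivalate are relied on for this.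

Step 11
Reactants: 14 [(1S)-2,6,6-trimethylcyclohex-2-en-1-yl]methyl pivalate
Product: 15 [(1S)-2,6,6-trimethylcyclohex-2-en-1-yl]methanol
Conditions: i-Bu2AlH (2.2 equiv), CH2Cl2, −78 °C
Reagents that add atoms: none
Why: reductive ester cleavage, which removes the pivalate without base and leaves the stereocentre and the ring alkene untouched.

Step 12
Reactants: 15 [(1S)-2,6,6-trimethylcyclohex-2-en-1-yl]methanol
Product: 16 (1S)-2,6,6-trimethylcyclohex-2-ene-1-carbaldehyde
Conditions: Dess–Martin periodinane [1,1,1-triacetoxy-1,1-dihydro-1,2-benziodoxol-3(1H)-one], NaHCO3, CH2Cl2, 0 °C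
Reagents that add atoms: none
Why: Dess–Martin oxidation under bicarbonate buffer is neutral and fast, which should limit epimerisation at C6 and migration of the ring double bond into conjugation.

Step 13
Reactants: 16 (1S)-2,6,6-trimethylcyclohex-2-ene-1-carbaldehyde
Product: 17 (E)-4-[(1S)-2,6,6-trimethylcyclohex-2-en-1-yl]but-3-en-2-one
Conditions: (MeO)2P(O)CH2COCH3, Ba(OH)2, THF–H2O (40:1), 23 °C
Reagents that add atoms: dimethyl (2-oxopropyl)phosphonate COP(=O)(CC(C)=O)OC
Why: Horner–Wadsworth–Emmons olefination under heterogeneous Ba(OH)2, conditions used for epimerisable α-branched aldehydes, should give the E enone while the more acidic ketophosphonate takes up the base.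

Step 14
Reactants: 17 (E)-4-[(1S)-2,6,6-trimethylcyclohex-2-en-1-yl]but-3-en-2-one
Product: 18 (E)-3-methyl-1-[(1S)-2,6,6-trimethylcyclohex-2-en-1-yl]penta-1,4-dien-3-ol
Conditions: CH2=CHMgBr, THF, −20 → 0 °C
Reagents that add atoms: vinylmagnesium bromide C=C[Mg]Br
Why: Grignard 1,2-addition to an ionone-type enone gives the tertiary bis-allylic carbinol, whose new centre is lost in the next step and so may be a mixture.

Step 15
Reactants: 18 (E)-3-methyl-1-[(1S)-2,6,6-trimethylcyclohex-2-en-1-yl]penta-1,4-dien-3-ol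
Product: 19 [(2E,4E)-3-methyl-5-[(1S)-2,6,6-trimethylcyclohex-2-en-1-yl]penta-2,4-dien-1-yl]triphenylphosphonium bromide
Conditions: PPh3·HBr, MeOH, 0 → 23 °C
Reagents that add atoms: triphenylphosphine hydrobromide Br.c1ccc(cc1)P(c1ccccc1)c1ccccc1
Why: phosphonium salt formation with allylic transposition, in which the mild acid ionises the tertiary bis-allylic alcohol and the phosphine captures the pentadienyl cation at its primary end, the 2E salt being purified by crystallisation.

Step 16
Reactants: 19 [(2E,4E)-3-methyl-5-[(1S)-2,6,6-trimethylcyclohex-2-en-1-yl]penta-2,4-dien-1-yl]triphenylphosphonium bromide; 20 (2E,4E,6E)-2,7-dimethylocta-2,4,6-trienedial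
Product: 22 (2E,4E,6E,8E,10E,12E)-2,7,11-trimethyl-13-[(1S)-2,6,6-trimethylcyclohex-2-en-1-yl]trideca-2,4,6,8,10,12-hexaenal, via ylide 21 (not isolated)
Conditions: 20 (2.5 equiv), NaOMe, MeOH–CH2Cl2, 0 → 23 °C; then heptane, 80 °C
Reagents that add atoms: none
Why: Wittig olefination in which an excess of the dialdehyde favours mono-condensation and the hindered Z isomer at the new C11=C12 bond should relax to E on warming.

Step 17
Reactants: 22 (2E,4E,6E,8E,10E,12E)-2,7,11-trimethyl-13-[(1S)-2,6,6-trimethylcyclohex-2-en-1-yl]trideca-2,4,6,8,10,12-hexaenal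
Product: 23 (2E,4E,6E,8E,10E,12E)-2,7,11-trimethyl-13-[(1S)-2,6,6-trimethylcyclohex-2-en-1-yl]trideca-2,4,6,8,10,12-hexaen-1-ol
Conditions: NaBH4, EtOH–THF, 0 °C
Reagents that add atoms: none
Why: borohydride reduction of a polyenal is 1,2-selective and gives the primary polyenylic alcohol.

Step 18
Reactants: 23 (2E,4E,6E,8E,10E,12E)-2,7,11-trimethyl-13-[(1S)-2,6,6-trimethylcyclohex-2-en-1-yl]trideca-2,4,6,8,10,12-hexaen-1-ol
Product: 24 [(2E,4E,6E,8E,10E,12E)-2,7,11-trimethyl-13-[(1S)-2,6,6-trimethylcyclohex-2-en-1-yl]trideca-2,4,6,8,10,12-hexaen-1-yl]triphenylphosphonium bromide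
Conditions: PPh3·HBr, CH2Cl2–MeOH, 0 → 23 °C
Reagents that add atoms: triphenylphosphine hydrobromide Br.c1ccc(cc1)P(c1ccccc1)c1ccccc1
Why: phosphonium salt formation from a polyenylic alcohol, which ionises readily and is captured by the phosphine at the terminal carbon so that conjugation is kept.

Step 19
Reactants: 17 (E)-4-[(1S)-2,6,6-trimethylcyclohex-2-en-1-yl]but-3-en-2-one
Product: 25 2-methyl-2-[(E)-2-[(1S)-2,6,6-trimethylcyclohex-2-en-1-yl]ethenyl]-1,3-dioxolane
Conditions: HOCH2CH2OH, HC(OMe)3, p-toluenesulfonic acid (2 mol %), 23 °C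
Reagents that add atoms: ethane-1,2-diol OCCO
Why: acid-catalysed ketalisation driven by the orthoformate masks the side-chain ketone so that only the ring ketone made in step 20 is reduced in step 21, and catalytic acid at room temperature should not move either double bond.

Step 20
Reactants: 25 2-methyl-2-[(E)-2-[(1S)-2,6,6-trimethylcyclohex-2-en-1-yl]ethenyl]-1,3-dioxolane
Product: 26 (4S)-3,5,5-trimethyl-4-[(E)-2-(2-methyl-1,3-dioxolan-2-yl)ethenyl]cyclohex-2-en-1-one
Conditions: t-BuOOH (70% in water), NaOCl (aqueous), K2CO3, MeCN, 0 °C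
Reagents that add atoms: tert-butyl hydroperoxide CC(C)(C)OO
Why: radical allylic oxidation by tert-butylperoxyl radicals turns the ring CH2 next to the CH= terminus (C3) into the enone, as is known for α-ionone derivatives, while the C6–H shielded by the gem-dimethyl and C5-methyl groups should react more slowly so that C6 is kept.

Step 21
Reactants: 26 (4S)-3,5,5-trimethyl-4-[(E)-2-(2-methyl-1,3-dioxolan-2-yl)ethenyl]cyclohex-2-en-1-one
Product: 27 (1S,4S)-3,5,5-trimethyl-4-[(E)-2-(2-methyl-1,3-dioxolan-2-yl)ethenyl]cyclohex-2-en-1-ol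
Conditions: K[(s-Bu)3BH], THF, −78 °C
Reagents that add atoms: none
Why: 1,2-reduction of a β,β-disubstituted cyclohexenone by a bulky borohydride, where the C6 side chain should sit pseudoaxial to avoid allylic strain with the C5 methyl, the axial C1 methyl then shields the opposite face, and hydride is expected to enter syn to the side chain and place the hydroxyl trans to it, which is the (3S) configuration.

Step 22
Reactants: 27 (1S,4S)-3,5,5-trimethyl-4-[(E)-2-(2-methyl-1,3-dioxolan-2-yl)ethenyl]cyclohex-2-en-1-ol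
Product: 28 (E)-4-[(1S,4S)-4-hydroxy-2,6,6-trimethylcyclohex-2-en-1-yl]but-3-en-2-one
Conditions: pyridinium p-toluenesulfonate (10 mol %), acetone–H2O, 23 °C
Reagents that add atoms: water O
Why: acetal hydrolysis of an enone ketal proceeds under acid too weak to ionise the allylic C3 hydroxyl.

Step 23
Reactants: 28 (E)-4-[(1S,4S)-4-hydroxy-2,6,6-trimethylcyclohex-2-en-1-yl]but-3-en-2-one
Product: 29 (2E,4E)-5-[(1S,4S)-4-hydroxy-2,6,6-trimethylcyclohex-2-en-1-yl]-3-methylpenta-2,4-dienenitrile
Conditions: (EtO)2P(O)CH2CN, NaH, THF, 0 → 23 °C (anion preformed)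
Reagents that add atoms: diethyl (cyanomethyl)phosphonate CCOP(=O)(CC#N)OCC
Why: Horner–Wadsworth–Emmons olefination of the methyl ketone should give mainly the 2E dienenitrile (the 2Z isomer being separable), and the preformed phosphonate anion is too weak a base to deprotonate the hydroxyl or C6.

Step 24
Reactants: 29 (2E,4E)-5-[(1S,4S)-4-hydroxy-2,6,6-trimethylcyclohex-2-en-1-yl]-3-methylpenta-2,4-dienenitrile
Product: 31 (2E,4E)-5-[(1S,4S)-4-hydroxy-2,6,6-trimethylcyclohex-2-en-1-yl]-3-methylpenta-2,4-dienal, via aldimine 30 (not isolated)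
Conditions: i-Bu2AlH (2.5 equiv), CH2Cl2, −78 °C; then wet SiO2, 0 °C
Reagents that add atoms: water O
Why: nitrile-to-aldehyde reduction, in which i-Bu2AlH adds once to the nitrile and the aldimine is hydrolysed under nearly neutral conditions that spare the allylic alcohol.

Step 25
Reactants: 24 [(2E,4E,6E,8E,10E,12E)-2,7,11-trimethyl-13-[(1S)-2,6,6-trimethylcyclohex-2-en-1-yl]trideca-2,4,6,8,10,12-hexaen-1-yl]triphenylphosphonium bromide; 31 (2E,4E)-5-[(1S,4S)-4-hydroxy-2,6,6-trimethylcyclohex-2-en-1-yl]-3-methylpenta-2,4-dienal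
Product: 33 (3S,6S,6'S)-ε,ε-caroten-3-ol, via ylide 32 (not isolated)
Conditions: NaOMe, MeOH–CH2Cl2, 0 → 23 °C; then heptane, 80 °C
Reagents that add atoms: none
Why: Wittig olefination of a polyenyl ylide with a hydroxylated ε-end-group C15 aldehyde is an established way to join C11' to C12', the free hydroxyl being tolerated and the hindered Z isomer at the new bond expected to equilibrate to all-E on warming.

**Compound list**
1 | 5,5-dimethyldihydrofuran-2(3H)-one | CC1(C)CCC(=O)O1 | starting material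
2 | 5,5-dimethyltetrahydrofuran-2-ol (anomeric mixture) | CC1(C)CCC(O)O1 | intermediate
3 | ethyl 2-(triphenylphosphoranylidene)propanoate | CCOC(=O)C(C)=P(c1ccccc1)(c1ccccc1)c1ccccc1 | starting material
4 | ethyl (E)-6-hydroxy-2,6-dimethylhept-2-enoate | CCOC(=O)/C(C)=C/CCC(C)(C)O | intermediate
5 | ethyl (E)-2,6-dimethyl-6-[(trimethylsilyl)oxy]hept-2-enoate | CCOC(=O)/C(C)=C/CCC(C)(C)O[Si](C)(C)C | intermediate
6 | (E)-N-methoxy-N,2,6-trimethyl-6-[(trimethylsilyl)oxy]hept-2-enamide | CON(C)C(=O)/C(C)=C/CCC(C)(C)O[Si](C)(C)C | intermediate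
7 | (E)-1-chloro-3,7-dimethyl-7-[(trimethylsilyl)oxy]oct-3-en-2-one | ClCC(=O)/C(C)=C/CCC(C)(C)O[Si](C)(C)C | intermediate
8 | (E)-3,7-dimethyl-2-oxo-7-[(trimethylsilyl)oxy]oct-3-en-1-yl pivalate | CC(C)(C)C(=O)OCC(=O)/C(C)=C/CCC(C)(C)O[Si](C)(C)C | intermediate
9 | (2S,3E)-2-hydroxy-3,7-dimethyl-7-[(trimethylsilyl)oxy]oct-3-en-1-yl pivalate | CC(C)(C)C(=O)OC[C@@H](O)/C(C)=C/CCC(C)(C)O[Si](C)(C)C | intermediate
10 | (2S,3E)-3,7-dimethyl-2-[(phenylcarbamoyl)oxy]-7-[(trimethylsilyl)oxy]oct-3-en-1-yl pivalate | CC(C)(C)C(=O)OC[C@@H](OC(=O)Nc1ccccc1)/C(C)=C/CCC(C)(C)O[Si](C)(C)C | intermediate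
11 | chlorodimethylphenylsilane | C[Si](C)(Cl)c1ccccc1 | starting material
12 | (2E,4S)-4-[dimethyl(phenyl)silyl]-3,7-dimethyl-7-[(trimethylsilyl)oxy]oct-2-en-1-yl pivalate | CC(C)(O[Si](C)(C)C)CC[C@H]([Si](C)(C)c1ccccc1)/C(C)=C/COC(=O)C(C)(C)C | intermediate (not isolated)
13 | (2E,4S)-4-[dimethyl(phenyl)silyl]-7-hydroxy-3,7-dimethyloct-2-en-1-yl pivalate | CC(C)(O)CC[C@H]([Si](C)(C)c1ccccc1)/C(C)=C/COC(=O)C(C)(C)C | intermediate
14 | [(1S)-2,6,6-trimethylcyclohex-2-en-1-yl]methyl pivalate | CC1=CCCC(C)(C)[C@@H]1COC(=O)C(C)(C)C | intermediate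
15 | [(1S)-2,6,6-trimethylcyclohex-2-en-1-yl]methanol | CC1=CCCC(C)(C)[C@@H]1CO | intermediate
16 | (1S)-2,6,6-trimethylcyclohex-2-ene-1-carbaldehyde | CC1=CCCC(C)(C)[C@@H]1C=O | intermediate
17 | (E)-4-[(1S)-2,6,6-trimethylcyclohex-2-en-1-yl]but-3-en-2-one, (S)-α-ionone | CC1=CCCC(C)(C)[C@@H]1/C=C/C(C)=O | intermediate
18 | (E)-3-methyl-1-[(1S)-2,6,6-trimethylcyclohex-2-en-1-yl]penta-1,4-dien-3-ol (mixture at the carbinol carbon) | CC1=CCCC(C)(C)[C@@H]1/C=C/C(C)(O)C=C | intermediate
19 | [(2E,4E)-3-methyl-5-[(1S)-2,6,6-trimethylcyclohex-2-en-1-yl]penta-2,4-dien-1-yl]triphenylphosphonium bromide | CC1=CCCC(C)(C)[C@@H]1/C=C/C(C)=C/C[P+](c1ccccc1)(c1ccccc1)c1ccccc1.[Br-] | intermediate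
20 | (2E,4E,6E)-2,7-dimethylocta-2,4,6-trienedial | O=C/C(C)=C/C=C/C=C(C)/C=O | starting material
21 | [(2E,4E)-3-methyl-5-[(1S)-2,6,6-trimethylcyclohex-2-en-1-yl]penta-2,4-dien-1-ylidene]triphenylphosphorane | CC1=CCCC(C)(C)[C@@H]1/C=C/C(C)=C/C=P(c1ccccc1)(c1ccccc1)c1ccccc1 | intermediate (not isolated)
22 | (2E,4E,6E,8E,10E,12E)-2,7,11-trimethyl-13-[(1S)-2,6,6-trimethylcyclohex-2-en-1-yl]trideca-2,4,6,8,10,12-hexaenal | CC1=CCCC(C)(C)[C@@H]1/C=C/C(C)=C/C=C/C(C)=C/C=C/C=C(C)/C=O | intermediate
23 | (2E,4E,6E,8E,10E,12E)-2,7,11-trimethyl-13-[(1S)-2,6,6-trimethylcyclohex-2-en-1-yl]trideca-2,4,6,8,10,12-hexaen-1-ol | CC1=CCCC(C)(C)[C@@H]1/C=C/C(C)=C/C=C/C(C)=C/C=C/C=C(C)/CO | intermediate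
24 | [(2E,4E,6E,8E,10E,12E)-2,7,11-trimethyl-13-[(1S)-2,6,6-trimethylcyclohex-2-en-1-yl]trideca-2,4,6,8,10,12-hexaen-1-yl]triphenylphosphonium bromide | CC1=CCCC(C)(C)[C@@H]1/C=C/C(C)=C/C=C/C(C)=C/C=C/C=C(C)/C[P+](c1ccccc1)(c1ccccc1)c1ccccc1.[Br-] | intermediate
25 | 2-methyl-2-[(E)-2-[(1S)-2,6,6-trimethylcyclohex-2-en-1-yl]ethenyl]-1,3-dioxolane | CC1=CCCC(C)(C)[C@@H]1/C=C/C1(C)OCCO1 | intermediate
26 | (4S)-3,5,5-trimethyl-4-[(E)-2-(2-methyl-1,3-dioxolan-2-yl)ethenyl]cyclohex-2-en-1-one | CC1=CC(=O)CC(C)(C)[C@@H]1/C=C/C1(C)OCCO1 | intermediate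
27 | (1S,4S)-3,5,5-trimethyl-4-[(E)-2-(2-methyl-1,3-dioxolan-2-yl)ethenyl]cyclohex-2-en-1-ol | CC1=C[C@@H](O)CC(C)(C)[C@@H]1/C=C/C1(C)OCCO1 | intermediate
28 | (E)-4-[(1S,4S)-4-hydroxy-2,6,6-trimethylcyclohex-2-en-1-yl]but-3-en-2-one | CC1=C[C@@H](O)CC(C)(C)[C@@H]1/C=C/C(C)=O | intermediate
29 | (2E,4E)-5-[(1S,4S)-4-hydroxy-2,6,6-trimethylcyclohex-2-en-1-yl]-3-methylpenta-2,4-dienenitrile | CC1=C[C@@H](O)CC(C)(C)[C@@H]1/C=C/C(C)=C/C#N | intermediate
30 | (2E,4E)-5-[(1S,4S)-4-hydroxy-2,6,6-trimethylcyclohex-2-en-1-yl]-3-methylpenta-2,4-dien-1-imine (as its N-aluminium derivative) | CC1=C[C@@H](O)CC(C)(C)[C@@H]1/C=C/C(C)=C/C=N | intermediate (not isolated)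
31 | (2E,4E)-5-[(1S,4S)-4-hydroxy-2,6,6-trimethylcyclohex-2-en-1-yl]-3-methylpenta-2,4-dienal | CC1=C[C@@H](O)CC(C)(C)[C@@H]1/C=C/C(C)=C/C=O | intermediate
32 | [(2E,4E,6E,8E,10E,12E)-2,7,11-trimethyl-13-[(1S)-2,6,6-trimethylcyclohex-2-en-1-yl]trideca-2,4,6,8,10,12-hexaen-1-ylidene]triphenylphosphorane | CC1=CCCC(C)(C)[C@@H]1/C=C/C(C)=C/C=C/C(C)=C/C=C/C=C(C)/C=P(c1ccccc1)(c1ccccc1)c1ccccc1 | intermediate (not isolated)
33 | (3S,6S,6'S)-ε,ε-caroten-3-ol, CNP0153224.1 | CC1=CCCC(C)(C)[C@@H]1/C=C/C(C)=C/C=C/C(C)=C/C=C/C=C(C)/C=C/C=C(C)/C=C/[C@@H]1C(C)=C[C@@H](O)CC1(C)C | target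

**Count and risks**
Total steps: 25. Longest linear sequence: 20 steps (steps 1–13, 19–24 and 25).

Step 10. Ring closure may be outrun by protonolysis of the C–Si bond by the acid released on ionisation, by proton loss from the C1 cation, or by silicon-assisted loss of the pivalate to a diene. The fallback sets out from carbamate 10: the methanolysis at the end of step 9 is left out, the tertiary trimethylsilyl ether 12 is isolated, and it is ionised with a substoichiometric amount of Me3SiOSO2CF3 in CH2Cl2 at −78 °C in the presence of the hindered pyridine. The leaving group then departs as a siloxane and no Brønsted acid is produced. The route is rejoined at 14; no compound outside the list is needed (F0).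

Step 13. Deprotonation at C6 of the β,γ-unsaturated aldehyde under the basic conditions may erode the configuration or move the ring double bond into conjugation, and the hindered aldehyde may olefinate slowly. The fallback sets out from 16 and avoids base while the aldehyde is present. A Mukaiyama aldol addition of 2-(trimethylsilyloxy)propene (BF3·OEt2, CH2Cl2, −78 °C) should give 4-hydroxy-4-[(1S)-2,6,6-trimethylcyclohex-2-en-1-yl]butan-2-one F1. Mesylation (MeSO2Cl, Et3N, 0 °C) gives 3-oxo-1-[(1S)-2,6,6-trimethylcyclohex-2-en-1-yl]butyl methanesulfonate F2. Addition of 1,8-diazabicyclo[5.4.0]undec-7-ene then removes the proton next to the ketone and eliminates the mesylate to give the E enone. The route is rejoined at 17.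

Step 21. Facial selectivity of hydride delivery may be poor, or hydride may enter anti to the side chain and give the cis alcohol. The fallback sets out from 26 and replaces substrate-controlled reduction by inversion. Whatever the ratio, the cis alcohol (1R,4S)-3,5,5-trimethyl-4-[(E)-2-(2-methyl-1,3-dioxolan-2-yl)ethenyl]cyclohex-2-en-1-ol F3 is separated and subjected to a Mitsunobu reaction (4-nitrobenzoic acid, PPh3, diisopropyl azodicarboxylate, THF, 0 °C). This should give (1S,4S)-3,5,5-trimethyl-4-[(E)-2-(2-methyl-1,3-dioxolan-2-yl)ethenyl]cyclohex-2-en-1-yl 4-nitrobenzoate F4 with inversion at the carbinol carbon. Methanolysis (K2CO3, MeOH, 23 °C) then gives the trans alcohol, and the route is rejoined at 27.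

Further compounds
F0 | step 10 | none | none
F1 | step 13 | 4-hydroxy-4-[(1S)-2,6,6-trimethylcyclohex-2-en-1-yl]butan-2-one | CC1=CCCC(C)(C)[C@@H]1C(O)CC(C)=O
F2 | step 13 | 3-oxo-1-[(1S)-2,6,6-trimethylcyclohex-2-en-1-yl]butyl methanesulfonate | CC1=CCCC(C)(C)[C@@H]1C(OS(C)(=O)=O)CC(C)=O
F3 | step 21 | (1R,4S)-3,5,5-trimethyl-4-[(E)-2-(2-methyl-1,3-dioxolan-2-yl)ethenyl]cyclohex-2-en-1-ol | CC1=C[C@H](O)CC(C)(C)[C@@H]1/C=C/C1(C)OCCO1
F4 | step 21 | (1S,4S)-3,5,5-trimethyl-4-[(E)-2-(2-methyl-1,3-dioxolan-2-yl)ethenyl]cyclohex-2-en-1-yl 4-nitrobenzoate | CC1=C[C@@H](OC(=O)c2ccc(cc2)[N+](=O)[O-])CC(C)(C)[C@@H]1/C=C/C1(C)OCCO1
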